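The number I start from is 0.100 mM: that much protic impurity meets 2.0 mM of starting material in a closed flask. The impurity is the limiting reagent, and each mole of it turns one mole of starting material into quenched substrate irreversibly. Its charge is therefore worth 5.00% of the starting material, and that is the first entry in my ledger.

starting material 2.0 mM; protic impurity 0.100 mM; time 2.0 h

- the state of affairs at 2.0 h: stopped, and by what, or still going (forward and back rates have come level / all of the starting material has reacted / it is still moving)
- amount of target at 2.0 h, in percent of the starting material charged

- the reaction counts as stopped when no species that holds the starting material changes by six tenths of a point or more over the second half of the time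
- run time (flask): 2.0 h

    starting material ⇌ target (K1 = 1.2, k1 = 0.039 s⁻¹)
    target ⇌ isomer of the product A (K2 = 1.9, k2 = 0.0090 s⁻¹)
    isomer of the product A ⇌ starting material (k3 = 0.015 s⁻¹)
    target ⇌ isomer of the product B (K4 = 1.4, k4 = 0.047 s⁻¹)
    starting material + protic impurity → quenched substrate (k5 = 41 M⁻¹ s⁻¹)

The remaining 95.0% stays in a reversible pool. Starting material gives target with constant 1.2, target gives isomer of the product A with 1.9 and isomer of the product B with 1.4, and isomer of the product A returns to starting material. For each part of starting material at level rates, the pool holds 6.16 parts in total. Target then stands at 19.5%, and this target share, the fraction of the pool that is target at level rates, is what I carry.

Now I count half-lives. The slowest relaxation, between target and isomer of the product A, takes 0.841 min, so 2.0 h holds 143 of them. With starting material at its part of the pool, the impurity has a half-life near 0.868 min, which gives about 138 half-lives. The books close with quenched substrate at 5.00% and target at 18.5%, beside isomer of the product A at 35.1%, isomer of the product B at 25.9% and starting material at 15.4%.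

The forecast says that forward and back rates have come level and puts target at 19.1%, between 18.7% and 19.6%, holding that “All the isomerisation steps relax within minutes”. It takes the share as about 0.20 and stands 0.60 percentage points above my figure.

In the simulation of this flask at 2.0 h, forward and back rates have come level, and target stands at 18.5%. That is my 19.5% of the 95.0% left in the pool. The forecast's figure counts as right within the tolerance on the answer, though the simulated value lies below the low end of the forecast's own range.

The neighbouring flask is the same flask read at 5.0 h. Its count is 357 half-lives of the target and isomer of the product A relaxation, and its impurity charge is unchanged, so I book 19.5% of the same pool again, 18.5%. That neighbouring flask reads 18.5% target, with 0% of its impurity left, 15.4% starting material, 35.2% isomer of the product A and 25.9% isomer of the product B.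

The constants used here were chosen freely.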